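**Plan**

- Retrosynthesis: first the two benzyl ethers and the one methyl ether peri to a carbonyl are put back on the phenols. Then ring C of unit 2 is cut at O1''–C8a'' and C2''–C3'', which takes out 4-methoxybenzaldehyde and leaves an aryl fluoride and a CH2 ketone. Then C3–C3'' is cut (enolate plus phenacyl bromide), then the C2–aryl bond of unit 1 (chromone plus arylboronic acid).
- Forward: ring C of unit 1 is closed as a chromone on ring A, the 2-aryl group is added, C3 is alkylated to a 1,4-diketone, ring C of unit 2 is annulated in one operation, and the three phenols are freed.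
- Enabling feature: in unit 2, O1'' sits on C8a'', the ring A carbon ortho to the C4'' ketone and meta to both ring A oxygens (C5'', C7''), so a fluorine at C8a'' is an activated SNAr leaving group. C3'' is the α-carbon of the same ketone and C2'' is the carbonyl carbon of a non-enolisable aldehyde, so the aldehyde C=O can be inserted between C3'' and C8a''.
- Stereochemistry: C2 from a chiral rhodium catalyst; C3 by alkylation anti to the 2-aryl group (trans); C2''/C3'' cis from a Z-enolate syn-aldol; C3'' relative to C3 from allylic strain in that enolate.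

Key step: step 5

Remark: the SMILES is read as 2,3-trans (2S,3R) in the 5,7-dihydroxy unit (unit 1, plain locants) and 2,3-cis (2''S,3''S) in the 5-hydroxy-7-methoxy unit (unit 2, double-primed locants); ring A is the benzo ring and ring C the pyranone ring of each unit.

**Route**

Step 1
Reactants: 1 1-[2,4-bis(benzyloxy)-6-hydroxyphenyl]ethan-1-one
Product: 3 5,7-bis(benzyloxy)-4H-chromen-4-one, via enaminone 2 (not isolated)
Conditions: Me2NCH(OMe)2, toluene, 100 °C; evaporate; conc. HCl, CH2Cl2, 25–40 °C
Reagents that add atoms: N,N-dimethylformamide dimethyl acetal, COC(OC)N(C)C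
Why: Condensation of the methyl ketone with the amide acetal gives the enaminone, and acid then closes ring C by attack of the phenol on the enaminone carbon with loss of dimethylamine (standard chromone synthesis from 2'-hydroxyacetophenones).

Step 2
Reactants: 3 5,7-bis(benzyloxy)-4H-chromen-4-one; 4 (4-methoxyphenyl)boronic acid
Product: 5 (2S)-5,7-bis(benzyloxy)-2-(4-methoxyphenyl)chroman-4-one
Conditions: [Rh(OH)(cod)]2 (cat., monovalent rhodium; cod = cycloocta-1,5-diene), MeO-F12-BIPHEP (2,2'-bis[bis(3,4,5-trifluorophenyl)phosphino]-6,6'-dimethoxybiphenyl; the enantiomer that leads to 2S), toluene/H2O, 25 °C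
Reagents that add atoms: none
Why: Rhodium-catalysed asymmetric 1,4-addition of an arylboronic acid to the chromone enone (Hayashi–Miyaura type), in which the aryl–rhodium species adds to C2 on the face fixed by the chiral bisphosphine and the rhodium enolate is protonated by water, so C2 is set as S by the catalyst.

Step 3
Reactants: 6 1-fluoro-3,5-dimethoxybenzene; 7 bromoacetyl bromide
Product: 8 2-bromo-1-(2-fluoro-4,6-dimethoxyphenyl)ethan-1-one
Conditions: AlCl3, CH2Cl2, −10 → 0 °C
Reagents that add atoms: none
Why: Friedel–Crafts acylation should go mainly at the position between fluorine and one methoxy group (para to the other), which is doubly activated and less hindered than the position between the two methoxy groups.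

Step 4
Reactants: 5 (2S)-5,7-bis(benzyloxy)-2-(4-methoxyphenyl)chroman-4-one; 8 2-bromo-1-(2-fluoro-4,6-dimethoxyphenyl)ethan-1-one
Product: 10 (2S,3R)-5,7-bis(benzyloxy)-3-[2-(2-fluoro-4,6-dimethoxyphenyl)-2-oxoethyl]-2-(4-methoxyphenyl)chroman-4-one, via lithium enolate 9 (not isolated)
Conditions: LiN(SiMe3)2, THF, −78 °C; then 8, −78 → −40 °C; AcOH quench
Reagents that add atoms: none
Why: SN2 alkylation of a kinetic ketone lithium enolate by an α-bromo ketone whose carbonyl is shielded by its two ortho substituents; at −78 °C enolate 9 should not open ring C by loss of the electron-rich phenoxide, so C2 keeps its configuration, and the bromide approaches C3 anti to the 2-aryl group to give the trans (2S,3R) product, which is also the more stable epimer.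

Step 5
Reactants: 10 (2S,3R)-5,7-bis(benzyloxy)-3-[2-(2-fluoro-4,6-dimethoxyphenyl)-2-oxoethyl]-2-(4-methoxyphenyl)chroman-4-one; 11 4-methoxybenzaldehyde
Product: 14 (2S,3R)-5,7-bis(benzyloxy)-3-[(2S,3S)-5,7-dimethoxy-2-(4-methoxyphenyl)-4-oxochroman-3-yl]-2-(4-methoxyphenyl)chroman-4-one, via lithium Z-enolate 12 (not isolated), via lithium syn-aldolate 13 (not isolated)
Conditions: LiN(SiMe3)2 (1.05 equiv), THF, −78 °C; 11 (1.5 equiv), −78 °C; then DMPU, −78 → 0 °C; aq. NH4Cl
Reagents that add atoms: none
Why: Proposed new method: LiN(SiMe3)2 removes a proton from the CH2 next to the fluoroaryl ketone (the C3 methine of unit 1 is tertiary, shielded by the 2-aryl group and α to a less acidifying trialkoxyaryl ketone) to give Z-enolate 12, which adds to 11 through a closed six-membered lithium transition state to give aldolate 13, whose alkoxide then attacks the fluorine-bearing carbon ortho to the ketone and expels fluoride by addition–elimination. The closest known reaction types are the syn-selective lithium aldol of aryl ketone Z-enolates and the base-mediated cyclisation of 2-fluoroaryl β-dicarbonyl or β-hydroxy ketones to chromones and chromanones by intramolecular SNAr; running both in one flask so that an aldehyde C=O is inserted between C3'' and C8a'' is the new element. Ring C of unit 2 closes by 6-exo attack of the alkoxide on the aromatic carbon C8a'', which is activated by the ortho carbonyl and has its two methoxy groups meta, where they cannot donate into the anionic intermediate. C2'' and C3'' should come out cis because the Z-enolate and the chair transition state give the syn aldolate and the ring closure touches neither centre; the configuration at C3'' is controlled by C3, since allylic 1,3-strain holds the C3–H bond in the enolate plane and the aldehyde should approach anti to the C2 carbon that carries the aryl group, which corresponds to 3''S. The step needs ring closure to outrun retro-aldol equilibration and C3'' epimerisation, which the activated ortho-fluoro ketone, the excess aldehyde and the low temperature are meant to secure.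

Step 6
Reactants: 14 (2S,3R)-5,7-bis(benzyloxy)-3-[(2S,3S)-5,7-dimethoxy-2-(4-methoxyphenyl)-4-oxochroman-3-yl]-2-(4-methoxyphenyl)chroman-4-one
Product: 15 (2S,3R)-5,7-dihydroxy-3-[(2S,3S)-5-hydroxy-7-methoxy-2-(4-methoxyphenyl)-4-oxochroman-3-yl]-2-(4-methoxyphenyl)chroman-4-one
Conditions: BCl3, C6HMe5, CH2Cl2, −78 → 0 °C; MeOH, then aq. NaHCO3
Reagents that add atoms: none
Why: BCl3 cleaves aryl benzyl ethers at low temperature (the benzyl cation is trapped by pentamethylbenzene) and on warming removes only the methyl ether peri to the C4'' carbonyl through a boron chelate, so the 7''-methoxy and both 4'-methoxy groups stay, and the non-basic medium should leave the 2,3-cis unit unepimerised.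

**Compound list**

1 | 1-[2,4-bis(benzyloxy)-6-hydroxyphenyl]ethan-1-one | CC(=O)c1c(O)cc(OCc2ccccc2)cc1OCc1ccccc1 | starting material
2 | (E)-1-[2,4-bis(benzyloxy)-6-hydroxyphenyl]-3-(dimethylamino)prop-2-en-1-one (enaminone) | CN(C)/C=C/C(=O)c1c(O)cc(OCc2ccccc2)cc1OCc1ccccc1 | intermediate
3 | 5,7-bis(benzyloxy)-4H-chromen-4-one | O=c1ccoc2cc(OCc3ccccc3)cc(OCc3ccccc3)c12 | intermediate
4 | (4-methoxyphenyl)boronic acid | COc1ccc(B(O)O)cc1 | starting material
5 | (2S)-5,7-bis(benzyloxy)-2-(4-methoxyphenyl)chroman-4-one | COc1ccc([C@@H]2CC(=O)c3c(OCc4ccccc4)cc(OCc4ccccc4)cc3O2)cc1 | intermediate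
6 | 1-fluoro-3,5-dimethoxybenzene | COc1cc(F)cc(OC)c1 | starting material
7 | bromoacetyl bromide | O=C(Br)CBr | starting material
8 | 2-bromo-1-(2-fluoro-4,6-dimethoxyphenyl)ethan-1-one | COc1cc(F)c(C(=O)CBr)c(OC)c1 | intermediate
9 | lithium (2S)-5,7-bis(benzyloxy)-2-(4-methoxyphenyl)-2H-chromen-4-olate (lithium enolate of 5) | [Li]OC1=C[C@@H](c2ccc(OC)cc2)Oc2cc(OCc3ccccc3)cc(OCc3ccccc3)c21 | intermediate
10 | (2S,3R)-5,7-bis(benzyloxy)-3-[2-(2-fluoro-4,6-dimethoxyphenyl)-2-oxoethyl]-2-(4-methoxyphenyl)chroman-4-one | COc1ccc([C@H]2Oc3cc(OCc4ccccc4)cc(OCc4ccccc4)c3C(=O)[C@@H]2CC(=O)c2c(F)cc(OC)cc2OC)cc1 | intermediate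
11 | 4-methoxybenzaldehyde | COc1ccc(C=O)cc1 | starting material
12 | lithium (Z)-2-[(2S,3R)-5,7-bis(benzyloxy)-2-(4-methoxyphenyl)-4-oxochroman-3-yl]-1-(2-fluoro-4,6-dimethoxyphenyl)ethen-1-olate (lithium Z-enolate of 10) | COc1ccc([C@H]2Oc3cc(OCc4ccccc4)cc(OCc4ccccc4)c3C(=O)[C@@H]2/C=C(\O[Li])c2c(F)cc(OC)cc2OC)cc1 | intermediate
13 | lithium (1S,2S)-2-[(2S,3R)-5,7-bis(benzyloxy)-2-(4-methoxyphenyl)-4-oxochroman-3-yl]-3-(2-fluoro-4,6-dimethoxyphenyl)-1-(4-methoxyphenyl)-3-oxopropan-1-olate (lithium syn-aldolate) | COc1ccc([C@H]2Oc3cc(OCc4ccccc4)cc(OCc4ccccc4)c3C(=O)[C@@H]2[C@H](C(=O)c2c(F)cc(OC)cc2OC)[C@H](O[Li])c2ccc(OC)cc2)cc1 | intermediate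
14 | (2S,3R)-5,7-bis(benzyloxy)-3-[(2S,3S)-5,7-dimethoxy-2-(4-methoxyphenyl)-4-oxochroman-3-yl]-2-(4-methoxyphenyl)chroman-4-one | COc1ccc([C@H]2Oc3cc(OCc4ccccc4)cc(OCc4ccccc4)c3C(=O)[C@@H]2[C@@H]2C(=O)c3c(OC)cc(OC)cc3O[C@@H]2c2ccc(OC)cc2)cc1 | intermediate
15 | (2S,3R)-5,7-dihydroxy-3-[(2S,3S)-5-hydroxy-7-methoxy-2-(4-methoxyphenyl)-4-oxochroman-3-yl]-2-(4-methoxyphenyl)chroman-4-one | COc1ccc([C@H]2Oc3cc(O)cc(O)c3C(=O)[C@@H]2[C@@H]2C(=O)c3c(O)cc(OC)cc3O[C@@H]2c2ccc(OC)cc2)cc1 | target

**Count and risks**

Total steps: 6. Longest linear sequence: 5 steps (steps 1, 2, 4, 5, 6); step 3 is a one-step side branch.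

Step 5 (most at risk). The lithium aldolate may revert by retro-aldol before the ring closes, which would erode the syn relationship and favour the trans ring; the face selectivity at C3'' may be poor; or the base may enolise the wrong ketone. The fallback separates the two bond formations, each with known chemistry. From 10, soft enolisation with Bu2BOTf/iPr2NEt (CH2Cl2, −78 °C) and addition of 11 should give, after oxidative work-up, the isolated syn-aldol (2S,3R)-5,7-bis(benzyloxy)-3-[(1S,2S)-3-(2-fluoro-4,6-dimethoxyphenyl)-1-hydroxy-1-(4-methoxyphenyl)-3-oxopropan-2-yl]-2-(4-methoxyphenyl)chroman-4-one F1. Boron aldolates do not revert, the Z-enolate again leads to syn, and a diisopinocampheylboron triflate of either hand can add reagent control over the C3'' face. F1 is then cyclised in a separate operation by intramolecular SNAr with Cs2CO3 in DMF at 0–25 °C, which comes back to the route at 14.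

Step 4. Proton transfer from 8 to enolate 9, attack on the carbonyl of 8, or opening of ring C of the enolate with loss of the C2 configuration may take over. The fallback replaces the two-electron alkylation by a radical addition. From 5, Me3SiOTf/Et3N (CH2Cl2, 0 °C) should give, without a free enolate, the silyl enol ether {[(2S)-5,7-bis(benzyloxy)-2-(4-methoxyphenyl)-2H-chromen-4-yl]oxy}trimethylsilane F2. Visible-light photoredox coupling of F2 with 8 (Ru(bpy)3Cl2, divalent ruthenium, blue light, MeCN, 25 °C) lets the phenacyl radical add to C3 anti to the 2-aryl group; oxidation and loss of the silyl group then come back to the route at 10.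

Step 6. The Lewis acid may epimerise C3'' (cis to trans), open ring C, or remove a second methyl ether. The fallback removes the groups in two stages of different type. From 14, hydrogenolysis (H2, Pd/C, zerovalent palladium, EtOAc/THF, 25 °C) removes the two benzyl groups under neutral conditions to give (2S,3R)-3-[(2S,3S)-5,7-dimethoxy-2-(4-methoxyphenyl)-4-oxochroman-3-yl]-5,7-dihydroxy-2-(4-methoxyphenyl)chroman-4-one F3. The methyl ether peri to the C4'' carbonyl is then cleaved by chelation with MgI2·OEt2 (THF, 50 °C), which comes back to the route at 15.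

**Further compounds**

F1 | step 5 | (2S,3R)-5,7-bis(benzyloxy)-3-[(1S,2S)-3-(2-fluoro-4,6-dimethoxyphenyl)-1-hydroxy-1-(4-methoxyphenyl)-3-oxopropan-2-yl]-2-(4-methoxyphenyl)chroman-4-one | COc1ccc([C@H]2Oc3cc(OCc4ccccc4)cc(OCc4ccccc4)c3C(=O)[C@@H]2[C@H](C(=O)c2c(F)cc(OC)cc2OC)[C@H](O)c2ccc(OC)cc2)cc1
F2 | step 4 | {[(2S)-5,7-bis(benzyloxy)-2-(4-methoxyphenyl)-2H-chromen-4-yl]oxy}trimethylsilane | C[Si](C)(C)OC1=C[C@@H](c2ccc(OC)cc2)Oc2cc(OCc3ccccc3)cc(OCc3ccccc3)c21
F3 | step 6 | (2S,3R)-3-[(2S,3S)-5,7-dimethoxy-2-(4-methoxyphenyl)-4-oxochroman-3-yl]-5,7-dihydroxy-2-(4-methoxyphenyl)chroman-4-one | COc1ccc([C@H]2Oc3cc(O)cc(O)c3C(=O)[C@@H]2[C@@H]2C(=O)c3c(OC)cc(OC)cc3O[C@@H]2c2ccc(OC)cc2)cc1
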